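(The runs were generated by integration from invented constants.)

In a one-step world the fall of G would be the conversion. In this flask, what leaves the solid stands first as dissolved L, which counts as not reacted, so conversion is J plus Z.

| flask | G | Q | remark | time |
|---|---|---|---|---|
| violet | 0.068 M | 0.80 equiv | the very flask that is asked about, followed so far |  |
| flask | 0.068 M | 0.800 equiv |  | 2.0 min |

violet run (percent of the G charged)

| time / s | G / % | J / % |
|---|---|---|
| 10.0 | 31.2 | 9.2 |
| 15.0 | 16.0 | 14.0 |
| 20.0 | 2.2 | 15.5 |

(standard deviation of a reading: 1 percentage point)

- at 2.0 min, what has stopped the reaction, if anything has (for what has run out or reacted, a solid counts together with what of it has only dissolved) (it is still moving / all of G has reacted)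
- part of the G that has turned into other species by 2.0 min (what has only dissolved does not count)
- amount of J at 2.0 min, in percent of the G charged

- in percentages every species weighs as the G in it: one Z counts as two
- as a solid, counted per litre of solution: G
- the numbers in the tables scatter by 1 percentage point (one standard deviation)
- what may be going on: G <-> L; L + Q -> J; 2 L -> Z; Q -> E
- at the start none of G is in solution
- what has only dissolved of G counts as not reacted
- the reaction counts as stopped when no species that holds the G changes by six tenths of a point or more over the second half of the time

1. I drew G first. It lost 69 percentage points by 10.0 s, then less than that, 29 points, over the next 10.0 s. That straight stretch reaches zero near 20.8 s.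

2. I followed one molecule of L at its fork. Over that stretch J gained 6.3 points, so J took 21.7% of what left the solid. I took L as roughly level, which leaves a drain of 23 points towards Z.

3. At 20.0 s the pool P, meaning L plus Z, stood at 82.3%. P over its drain rate gives 36.3 s. This τ is my clearing time, the second-order half-life of L at level P.

4. I let the tail follow L = P/(1 + t/τ), with t counted from 20.0 s. That put L at 39.2% at mid-time and 21.9% at 2.0 min. I therefore committed to a flask still moving, with conversion near 78.1%. Because P holds some Z, that is a low figure.

5. J's gain shrank to 1.5 points in the last interval, less than the 4.8 points before it. I expected a level a few points above the last reading.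

The forecast, which parted from my reckoning on the stop and the conversion, gave all of G has reacted, conversion 99.9% and J 18%, in its words “Conversion at 2 min is therefore essentially complete”.

The flask gave it is still moving, conversion 84.4% and J 20.5%.

    G ⇌ L, rate k1*(cs1 - [L]) while solid is left; crystals form when [L] > cs1 (solubility = 47.0 mM, k = 0.210 s⁻¹)
    L + Q → J (k = 0.810 L mol⁻¹ s⁻¹)
    2 L → Z (k = 0.340 L mol⁻¹ s⁻¹)
    Q → E (k = 0.0650 s⁻¹)

L still held 15.6% at 2.00 min, against the 21.9% that my τ gave, and a species moved 12 points over the second half. By the constant of the step that makes Z, the half-life of L at that level is 2.31 min, longer than the whole run of 2.0 min.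

For the same flask left until 5.0 min, P and τ give L 9.43% and conversion 90.6%. The computed flask holds L 6.78% and conversion 93.2%.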